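## Retrosynthetic overview

1. Ester C–O bond: allylic alcohol 27 plus silyl-protected (S)-3-hydroxy-2,2-dimethylbutanoic acid 31. The allylic OH comes from SeO2 oxidation of the exocyclic alkene, trans to the C6 bridge.
2. Spiroketal lactone: thermodynamic spirolactonisation of γ-keto acid 25. It is made by adding a Roche-ester-derived, orthoester-masked homoenolate (22) to spiro-γ-lactone 14 (fragment union).
3. Quaternary C6: anti-face alkylation of a bicyclo[3.1.1]heptane-6-carboxylate enolate. That ester comes from photochemical Wolff ring contraction of a bicyclo[3.2.1]octane α-diazoketone.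
4. Bicyclo[3.2.1]octane: (R)-proline-catalysed intramolecular aldol desymmetrisation of 2-(4-oxocyclohexyl)acetaldehyde. This is the key ring closure and fixes the absolute configuration of the core.
5. Ring order: cyclohexane (bought) → aldol bridge (later contracted to the cyclobutane) → oxolane (as lactone 14) → spiro γ-lactone.

Assumption: (R)-proline is taken to give the (1R,5S) bicycle 3, the mirror image of the sense known for (S)-proline-type catalysts in this class of aldolisation; if the sense were opposite, the other proline enantiomer is used and nothing else changes.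

## Route

Step 1
Reactants: 1 4-(2-hydroxyethyl)cyclohexan-1-ol (cis/trans mixture)
Product: 2 2-(4-oxocyclohexyl)acetaldehyde
Conditions: (COCl)2, DMSO, CH2Cl2, −78 °C; then Et3N, −78 → 0 °C
Reagents that add atoms: none
Why: Swern oxidation converts the primary and the secondary alcohol in one operation without over-oxidation, and the cis/trans mixture converges because no stereocentre remains.

Step 2
Reactants: 2 2-(4-oxocyclohexyl)acetaldehyde
Product: 3 (1R,5S,7S)-7-hydroxybicyclo[3.2.1]octan-2-one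
Conditions: (R)-proline (25 mol%), MeCN, rt, 48 h
Reagents that add atoms: none
Why: Enamine-mediated intramolecular aldol (5-enolexo) closes the bridging ring and desymmetrises the σ-symmetric keto aldehyde, the hydrogen-bonded (Houk–List) transition state selecting one of the two enantiotopic α-carbons (C1, C5) and holding the aldehyde oxygen endo (C7, erased in step 4).

Step 3
Reactants: 3 (1R,5S,7S)-7-hydroxybicyclo[3.2.1]octan-2-one
Product: 4 (1S,5S,7S)-2-methylidenebicyclo[3.2.1]octan-7-ol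
Conditions: Zn, CH2Br2, TiCl4, THF, 5 °C (preformed reagent); then 3, CH2Cl2, rt
Reagents that add atoms: dibromomethane, BrCBr
Why: Lombardo methylenation is non-basic, so the β-hydroxy ketone is methylenated without retro-aldol and the free hydroxyl is tolerated, with no stereocentre touched.

Step 4
Reactants: 4 (1S,5S,7S)-2-methylidenebicyclo[3.2.1]octan-7-ol
Product: 5 (1S,5S)-2-methylidenebicyclo[3.2.1]octan-7-one
Conditions: Dess–Martin periodinane, CH2Cl2, rt
Reagents that add atoms: none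
Why: Dess–Martin oxidation gives a β,γ-unsaturated ketone that can neither conjugate nor epimerise because the carbon between the two π-systems is a bridgehead.

Step 5
Reactants: 5 (1S,5S)-2-methylidenebicyclo[3.2.1]octan-7-one
Product: 7 (1S,5S)-6-diazo-2-methylidenebicyclo[3.2.1]octan-7-one, via trifluoroacetyl ketone 6 (not isolated)
Conditions: LiN(SiMe3)2, THF, −78 °C; CF3CO2CH2CF3; then MsN3, Et3N, H2O, MeCN, rt
Reagents that add atoms: methanesulfonyl azide, CS(=O)(=O)N=[N+]=[N-]
Why: Deacylative (Regitz-type) diazo transfer is regiospecific because only C6 can be enolised, C1 being a bridgehead.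

Step 6
Reactants: 7 (1S,5S)-6-diazo-2-methylidenebicyclo[3.2.1]octan-7-one
Product: 9 methyl (1R,5S)-2-methylidenebicyclo[3.1.1]heptane-6-carboxylate (mixture of C6 epimers), via ketene 8 (not isolated)
Conditions: hν (Hg lamp, Pyrex), MeOH, rt
Reagents that add atoms: methanol, CO
Why: Photochemical Wolff rearrangement of the s-cis-locked cyclic diazoketone contracts the five-membered ring to the cyclobutane with retention at the migrating bridgehead, methanol traps the ketene, and the C6 epimers converge in step 7.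

Step 7
Reactants: 9 methyl (1R,5S)-2-methylidenebicyclo[3.1.1]heptane-6-carboxylate
Product: 11 methyl (1S,5S,6S)-6-(2-tert-butoxy-2-oxoethyl)-2-methylidenebicyclo[3.1.1]heptane-6-carboxylate, via lithium enolate 10 (not isolated)
Conditions: LiN(iPr)2, THF, −78 °C; BrCH2CO2tBu, DMPU, −78 → −20 °C
Reagents that add atoms: tert-butyl bromoacetate, CC(C)(C)OC(=O)CBr
Why: Ester enolate alkylation sets the quaternary centre C6, since the syn face of the planar enolate carbon is blocked by the three-carbon bridge (C2–C4) and the electrophile enters anti, leaving the methyl ester syn to that bridge.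

Step 8
Reactants: 11 methyl (1S,5S,6S)-6-(2-tert-butoxy-2-oxoethyl)-2-methylidenebicyclo[3.1.1]heptane-6-carboxylate
Product: 12 2-[(1S,5S,6S)-6-(hydroxymethyl)-2-methylidenebicyclo[3.1.1]heptan-6-yl]ethan-1-ol
Conditions: LiAlH4, THF, 0 °C → reflux
Reagents that add atoms: none
Why: Hydride reduction takes both esters to primary alcohols (the hindered syn ester needs reflux) and leaves the alkene and all stereocentres untouched.

Step 9
Reactants: 12 2-[(1S,5S,6S)-6-(hydroxymethyl)-2-methylidenebicyclo[3.1.1]heptan-6-yl]ethan-1-ol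
Product: 14 (1S,5S,6S)-2-methylidenespiro[bicyclo[3.1.1]heptane-6,3'-oxolan]-5'-one, via lactol 13 (not isolated)
Conditions: TEMPO (20 mol%), PhI(OAc)2 (2.5 equiv), CH2Cl2, rt
Reagents that add atoms: none
Why: TEMPO-mediated oxidative lactonisation oxidises only the unhindered 2-hydroxyethyl arm, the shielded neopentyl syn-CH2OH traps the aldehyde as a lactol, and this is oxidised on to the γ-lactone, which closes the oxolane ring of the target.

Step 10
Reactants: 15 methyl (2R)-3-hydroxy-2-methylpropanoate (Roche ester)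
Product: 16 methyl (2S)-3-bromo-2-methylpropanoate
Conditions: CBr4, PPh3, CH2Cl2, 0 °C
Reagents that add atoms: carbon tetrabromide, BrC(Br)(Br)Br
Why: Appel bromination of the primary alcohol does not touch the α-stereocentre (the descriptor changes by priority only).

Step 11
Reactants: 16 methyl (2S)-3-bromo-2-methylpropanoate
Product: 17 (2S)-3-bromo-2-methylpropanoic acid
Conditions: 48% aq. HBr, 50 °C
Reagents that add atoms: water, O
Why: Acid-catalysed ester hydrolysis avoids the base-induced elimination to methacrylate, and HBr prevents halide exchange.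

Step 12
Reactants: 17 (2S)-3-bromo-2-methylpropanoic acid
Product: 19 (3-methyloxetan-3-yl)methyl (2S)-3-bromo-2-methylpropanoate, via acid chloride 18 (not isolated)
Conditions: (COCl)2, DMF (cat.), CH2Cl2, 0 °C → rt; then (3-methyloxetan-3-yl)methanol, pyridine, CH2Cl2, 0 °C
Reagents that add atoms: (3-methyloxetan-3-yl)methanol, CC1(CO)COC1
Why: Acylation of the oxetanyl alcohol via the acid chloride with the weak base pyridine at 0 °C avoids both ketene formation (racemisation) and HBr elimination.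

Step 13
Reactants: 19 (3-methyloxetan-3-yl)methyl (2S)-3-bromo-2-methylpropanoate
Product: 20 1-[(2S)-1-bromopropan-2-yl]-4-methyl-2,6,7-trioxabicyclo[2.2.2]octane
Conditions: BF3·OEt2 (0.25 equiv), CH2Cl2, −15 °C → rt; Et3N quench
Reagents that add atoms: none
Why: Lewis-acid-promoted oxetane ester to bicyclic orthoester rearrangement (OBO formation) masks the carboxyl at its own oxidation level and removes the acidity of the α-hydrogen.

Step 14
Reactants: 20 1-[(2S)-1-bromopropan-2-yl]-4-methyl-2,6,7-trioxabicyclo[2.2.2]octane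
Product: 21 1-[(2S)-1-iodopropan-2-yl]-4-methyl-2,6,7-trioxabicyclo[2.2.2]octane
Conditions: NaI, NaHCO3 (trace), butan-2-one, 80 °C
Reagents that add atoms: sodium iodide, [Na+].[I-]
Why: Finkelstein exchange under neutral conditions gives the primary iodide needed for clean lithium–iodine exchange, and the orthoester is stable without acid.

Step 15
Reactants: 21 1-[(2S)-1-iodopropan-2-yl]-4-methyl-2,6,7-trioxabicyclo[2.2.2]octane; 14 (1S,5S,6S)-2-methylidenespiro[bicyclo[3.1.1]heptane-6,3'-oxolan]-5'-one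
Product: 23 (4R)-1-[(1S,5S,6S)-6-(hydroxymethyl)-2-methylidenebicyclo[3.1.1]heptan-6-yl]-4-(4-methyl-2,6,7-trioxabicyclo[2.2.2]octan-1-yl)pentan-2-one (in equilibrium with its lactol), via organolithium 22 (not isolated)
Conditions: 21, t-BuLi (2.1 equiv), Et2O/pentane, −78 °C; then 14, THF, −78 °C; AcOH quench at −78 °C
Reagents that add atoms: none
Why: Lithium–iodine exchange gives a configurationally secure homoenolate equivalent (the stereocentre is β to lithium), and its single addition to the lactone stops at the tetrahedral lithium alkoxide at −78 °C.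

Step 16
Reactants: 23 (4R)-1-[(1S,5S,6S)-6-(hydroxymethyl)-2-methylidenebicyclo[3.1.1]heptan-6-yl]-4-(4-methyl-2,6,7-trioxabicyclo[2.2.2]octan-1-yl)pentan-2-one
Product: 24 3-hydroxy-2-(hydroxymethyl)-2-methylpropyl (2R)-5-[(1S,5S,6S)-6-(hydroxymethyl)-2-methylidenebicyclo[3.1.1]heptan-6-yl]-2-methyl-4-oxopentanoate
Conditions: PPTS (0.2 equiv), THF/H2O (4:1), rt
Reagents that add atoms: water, O
Why: Orthoester hydrolysis needs only very mild acid, which opens the cage to the dihydroxy ester and spares the acid-sensitive exocyclic alkene.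

Step 17
Reactants: 24 3-hydroxy-2-(hydroxymethyl)-2-methylpropyl (2R)-5-[(1S,5S,6S)-6-(hydroxymethyl)-2-methylidenebicyclo[3.1.1]heptan-6-yl]-2-methyl-4-oxopentanoate
Product: 26 (1S,5S,6S,5'R,4''R)-4''-methyl-2-methylidenedispiro[bicyclo[3.1.1]heptane-6,3'-oxolane-5',2''-oxolan]-5''-one, via keto acid 25 (not isolated)
Conditions: LiOH, THF/H2O, 0 °C → rt; 1 M HCl to pH 3, extract; then PPTS (0.2 equiv), 4 Å MS, CH2Cl2, rt, to equilibrium
Reagents that add atoms: lithium hydroxide, [Li+].[OH-]
Why: Saponification frees the γ-keto acid, which undergoes acid-catalysed dehydrative spiroketal-lactonisation with the neopentyl hydroxyl; the spiro centre equilibrates through the oxocarbenium ion under the same acid, so the material converges on the thermodynamic configuration, which has the oxolane CH2 and the C4'' methyl cis and pseudo-equatorial on the lactone and the oxolane oxygen pseudo-axial (anomeric effect).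

Step 18
Reactants: 26 (1S,5S,6S,5'R,4''R)-4''-methyl-2-methylidenedispiro[bicyclo[3.1.1]heptane-6,3'-oxolane-5',2''-oxolan]-5''-one
Product: 27 (1R,3S,5R,6S,5'R,4''R)-3-hydroxy-4''-methyl-2-methylidenedispiro[bicyclo[3.1.1]heptane-6,3'-oxolane-5',2''-oxolan]-5''-one
Conditions: SeO2 (0.3 equiv), t-BuOOH (3 equiv), CH2Cl2, 0 °C → rt
Reagents that add atoms: selenium dioxide, O=[Se]=O; tert-butyl hydroperoxide, CC(C)(C)OO
Why: Allylic oxidation (ene reaction then [2,3]-sigmatropic shift) has only C3 available and delivers oxygen on the face anti to the C6 bridge, as in β-pinene to trans-pinocarveol, which sets C3 as S.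

Step 19
Reactants: 28 ethyl 2,2-dimethyl-3-oxobutanoate
Product: 29 ethyl (3S)-3-hydroxy-2,2-dimethylbutanoate
Conditions: H2 (50 atm), RuCl2[(S)-BINAP] (0.5 mol%), EtOH, 60 °C
Reagents that add atoms: none
Why: Noyori asymmetric hydrogenation of the chelating β-keto ester gives the (S)-carbinol with (S)-BINAP, in the same sense as for acetoacetates.

Step 20
Reactants: 29 ethyl (3S)-3-hydroxy-2,2-dimethylbutanoate
Product: 30 ethyl (3S)-3-[(tert-butyldimethylsilyl)oxy]-2,2-dimethylbutanoate
Conditions: TBSOTf, 2,6-lutidine, CH2Cl2, 0 °C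
Reagents that add atoms: tert-butyldimethylsilyl trifluoromethanesulfonate, CC(C)(C)[Si](C)(C)OS(=O)(=O)C(F)(F)F
Why: Silyl triflate protects the hindered secondary alcohol, so the β-hydroxy acid cannot self-acylate or form a β-lactone later.

Step 21
Reactants: 30 ethyl (3S)-3-[(tert-butyldimethylsilyl)oxy]-2,2-dimethylbutanoate
Product: 31 (3S)-3-[(tert-butyldimethylsilyl)oxy]-2,2-dimethylbutanoic acid
Conditions: LiOH·H2O, THF/EtOH/H2O, 60 °C; then 1 M HCl to pH 3, 0 °C
Reagents that add atoms: lithium hydroxide, [Li+].[OH-]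
Why: Saponification of the hindered ester needs heat, which the silyl ether tolerates, and the quaternary α-carbon excludes epimerisation or elimination.

Step 22
Reactants: 31 (3S)-3-[(tert-butyldimethylsilyl)oxy]-2,2-dimethylbutanoic acid; 27 (1R,3S,5R,6S,5'R,4''R)-3-hydroxy-4''-methyl-2-methylidenedispiro[bicyclo[3.1.1]heptane-6,3'-oxolane-5',2''-oxolan]-5''-one
Product: 33 (1R,3S,5R,6S,5'R,4''R)-4''-methyl-2-methylidene-5''-oxodispiro[bicyclo[3.1.1]heptane-6,3'-oxolane-5',2''-oxolan]-3-yl (3S)-3-[(tert-butyldimethylsilyl)oxy]-2,2-dimethylbutanoate, via acid chloride 32 (not isolated)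
Conditions: 31, 1-chloro-N,N,2-trimethylprop-1-en-1-amine, CH2Cl2, rt; then 27, DMAP, Et3N, CH2Cl2, 40 °C
Reagents that add atoms: none
Why: DMAP-catalysed acylation with the neutrally generated acid chloride is the most forcing mild esterification for a pivalate-type acid and proceeds with retention at C3 because the C–O bond is not broken.

Step 23
Reactants: 33 (1R,3S,5R,6S,5'R,4''R)-4''-methyl-2-methylidene-5''-oxodispiro[bicyclo[3.1.1]heptane-6,3'-oxolane-5',2''-oxolan]-3-yl (3S)-3-[(tert-butyldimethylsilyl)oxy]-2,2-dimethylbutanoate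
Product: 34 (1R,3S,5R,6S,5'R,4''R)-4''-methyl-2-methylidene-5''-oxodispiro[bicyclo[3.1.1]heptane-6,3'-oxolane-5',2''-oxolan]-3-yl (3S)-3-hydroxy-2,2-dimethylbutanoate (target)
Conditions: HF·pyridine, pyridine, THF, 0 °C → rt
Reagents that add atoms: none
Why: Buffered fluoride desilylation removes the silyl ether without ionising the allylic ester, opening the spiroketal lactone or isomerising the alkene.

## Compound list

1 | 4-(2-hydroxyethyl)cyclohexan-1-ol (cis/trans) | OCCC1CCC(O)CC1 | starting material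
2 | 2-(4-oxocyclohexyl)acetaldehyde | O=CCC1CCC(=O)CC1 | intermediate
3 | (1R,5S,7S)-7-hydroxybicyclo[3.2.1]octan-2-one | O=C1CC[C@H]2C[C@@H]1[C@@H](O)C2 | intermediate
4 | (1S,5S,7S)-2-methylidenebicyclo[3.2.1]octan-7-ol | C=C1CC[C@H]2C[C@@H]1[C@@H](O)C2 | intermediate
5 | (1S,5S)-2-methylidenebicyclo[3.2.1]octan-7-one | C=C1CC[C@H]2C[C@@H]1C(=O)C2 | intermediate
6 | (1S,5S)-2-methylidene-6-(trifluoroacetyl)bicyclo[3.2.1]octan-7-one (as lithium enolate, C6 undefined) | C=C1CC[C@H]2C[C@@H]1C(=O)C2C(=O)C(F)(F)F | intermediate (not isolated)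
7 | (1S,5S)-6-diazo-2-methylidenebicyclo[3.2.1]octan-7-one | C=C1CC[C@H]2C[C@@H]1C(=O)C2=[N+]=[N-] | intermediate
8 | [(1S,5S)-2-methylidenebicyclo[3.1.1]heptan-6-ylidene]methanone (ketene) | C=C1CC[C@H]2C[C@@H]1C2=C=O | intermediate (not isolated)
9 | methyl (1R,5S)-2-methylidenebicyclo[3.1.1]heptane-6-carboxylate (C6 epimers) | C=C1CC[C@H]2C[C@@H]1C2C(=O)OC | intermediate
10 | lithium enolate of 9 | C=C1CC[C@H]2C[C@@H]1C2=C(OC)O[Li] | intermediate (not isolated)
11 | methyl (1S,5S,6S)-6-(2-tert-butoxy-2-oxoethyl)-2-methylidenebicyclo[3.1.1]heptane-6-carboxylate (ester syn, acetate arm anti to C2–C4) | C=C1CC[C@H]2C[C@@H]1[C@@]2(CC(=O)OC(C)(C)C)C(=O)OC | intermediate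
12 | 2-[(1S,5S,6S)-6-(hydroxymethyl)-2-methylidenebicyclo[3.1.1]heptan-6-yl]ethan-1-ol | C=C1CC[C@H]2C[C@@H]1[C@@]2(CCO)CO | intermediate
13 | (1S,5S,6S)-2-methylidenespiro[bicyclo[3.1.1]heptane-6,3'-oxolan]-5'-ol (lactol, anomers) | C=C1CC[C@H]2C[C@@H]1[C@@]21COC(O)C1 | intermediate (not isolated)
14 | (1S,5S,6S)-2-methylidenespiro[bicyclo[3.1.1]heptane-6,3'-oxolan]-5'-one | C=C1CC[C@H]2C[C@@H]1[C@@]21COC(=O)C1 | intermediate
15 | methyl (2R)-3-hydroxy-2-methylpropanoate | OC[C@@H](C)C(=O)OC | starting material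
16 | methyl (2S)-3-bromo-2-methylpropanoate | BrC[C@@H](C)C(=O)OC | intermediate
17 | (2S)-3-bromo-2-methylpropanoic acid | BrC[C@@H](C)C(=O)O | intermediate
18 | (2S)-3-bromo-2-methylpropanoyl chloride | BrC[C@@H](C)C(Cl)=O | intermediate (not isolated)
19 | (3-methyloxetan-3-yl)methyl (2S)-3-bromo-2-methylpropanoate | BrC[C@@H](C)C(=O)OCC1(C)COC1 | intermediate
20 | 1-[(2S)-1-bromopropan-2-yl]-4-methyl-2,6,7-trioxabicyclo[2.2.2]octane | BrC[C@@H](C)C12OCC(C)(CO1)CO2 | intermediate
21 | 1-[(2S)-1-iodopropan-2-yl]-4-methyl-2,6,7-trioxabicyclo[2.2.2]octane | IC[C@@H](C)C12OCC(C)(CO1)CO2 | intermediate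
22 | [(2R)-2-(4-methyl-2,6,7-trioxabicyclo[2.2.2]octan-1-yl)propyl]lithium | [Li]C[C@@H](C)C12OCC(C)(CO1)CO2 | intermediate (not isolated)
23 | (4R)-1-[(1S,5S,6S)-6-(hydroxymethyl)-2-methylidenebicyclo[3.1.1]heptan-6-yl]-4-(4-methyl-2,6,7-trioxabicyclo[2.2.2]octan-1-yl)pentan-2-one | C=C1CC[C@H]2C[C@@H]1[C@@]2(CC(=O)C[C@@H](C)C34OCC(C)(CO3)CO4)CO | intermediate
24 | 3-hydroxy-2-(hydroxymethyl)-2-methylpropyl (2R)-5-[(1S,5S,6S)-6-(hydroxymethyl)-2-methylidenebicyclo[3.1.1]heptan-6-yl]-2-methyl-4-oxopentanoate | C=C1CC[C@H]2C[C@@H]1[C@@]2(CC(=O)C[C@@H](C)C(=O)OCC(C)(CO)CO)CO | intermediate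
25 | (2R)-5-[(1S,5S,6S)-6-(hydroxymethyl)-2-methylidenebicyclo[3.1.1]heptan-6-yl]-2-methyl-4-oxopentanoic acid | C=C1CC[C@H]2C[C@@H]1[C@@]2(CC(=O)C[C@@H](C)C(=O)O)CO | intermediate (not isolated)
26 | (1S,5S,6S,5'R,4''R)-4''-methyl-2-methylidenedispiro[bicyclo[3.1.1]heptane-6,3'-oxolane-5',2''-oxolan]-5''-one | C=C1CC[C@H]2C[C@@H]1[C@@]21CO[C@@]2(C[C@@H](C)C(=O)O2)C1 | intermediate
27 | (1R,3S,5R,6S,5'R,4''R)-3-hydroxy-4''-methyl-2-methylidenedispiro[bicyclo[3.1.1]heptane-6,3'-oxolane-5',2''-oxolan]-5''-one (OH anti to the C6 bridge) | C=C1[C@@H](O)C[C@H]2C[C@@H]1[C@@]21CO[C@@]2(C[C@@H](C)C(=O)O2)C1 | intermediate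
28 | ethyl 2,2-dimethyl-3-oxobutanoate | CCOC(=O)C(C)(C)C(C)=O | starting material
29 | ethyl (3S)-3-hydroxy-2,2-dimethylbutanoate | CCOC(=O)C(C)(C)[C@H](C)O | intermediate
30 | ethyl (3S)-3-[(tert-butyldimethylsilyl)oxy]-2,2-dimethylbutanoate | CCOC(=O)C(C)(C)[C@H](C)O[Si](C)(C)C(C)(C)C | intermediate
31 | (3S)-3-[(tert-butyldimethylsilyl)oxy]-2,2-dimethylbutanoic acid | OC(=O)C(C)(C)[C@H](C)O[Si](C)(C)C(C)(C)C | intermediate
32 | (3S)-3-[(tert-butyldimethylsilyl)oxy]-2,2-dimethylbutanoyl chloride | ClC(=O)C(C)(C)[C@H](C)O[Si](C)(C)C(C)(C)C | intermediate (not isolated)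
33 | (1R,3S,5R,6S,5'R,4''R)-4''-methyl-2-methylidene-5''-oxodispiro[bicyclo[3.1.1]heptane-6,3'-oxolane-5',2''-oxolan]-3-yl (3S)-3-[(tert-butyldimethylsilyl)oxy]-2,2-dimethylbutanoate | C=C1[C@@H](OC(=O)C(C)(C)[C@H](C)O[Si](C)(C)C(C)(C)C)C[C@H]2C[C@@H]1[C@@]21CO[C@@]2(C[C@@H](C)C(=O)O2)C1 | intermediate
34 | (1R,3S,5R,6S,5'R,4''R)-4''-methyl-2-methylidene-5''-oxodispiro[bicyclo[3.1.1]heptane-6,3'-oxolane-5',2''-oxolan]-3-yl (3S)-3-hydroxy-2,2-dimethylbutanoate | C=C1[C@@H](OC(=O)C(C)(C)[C@H](C)O)C[C@H]2C[C@@H]1[C@@]21CO[C@@]2(C[C@@H](C)C(=O)O2)C1 | target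

## Step count and risks

Total step count: 23. Longest linear sequence: 15 steps (steps 1–9, 15–18, 22, 23).

**Step 2 (sense and level of induction in the aldol).** The fallback sets out from 2 and returns at 3. The aldol is run racemically (pyrrolidine, AcOH cat., MeCN), giving 3 together with its enantiomer (1S,5R,7R)-7-hydroxybicyclo[3.2.1]octan-2-one F1. The racemate is resolved by lipase-catalysed acetylation (Burkholderia cepacia lipase, vinyl acetate, MTBE). By the Kazlauskas rule the (7R)-alcohol reacts, giving (1S,5R,7R)-2-oxobicyclo[3.2.1]octan-7-yl acetate F2, and unreacted 3 is separated by chromatography and carried on.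

**Step 7 (facial selectivity at the quaternary C6).** The fallback sets out from 9 and returns at 14. If the electrophile is found to enter syn to the three-carbon bridge, the roles of the two carbons are exchanged. Enolate 10 is treated with monomeric formaldehyde to give methyl (1S,5S,6R)-6-(hydroxymethyl)-2-methylidenebicyclo[3.1.1]heptane-6-carboxylate F3, whose CH2OH then sits syn. TBSCl/imidazole gives methyl (1S,5S,6R)-6-{[(tert-butyldimethylsilyl)oxy]methyl}-2-methylidenebicyclo[3.1.1]heptane-6-carboxylate F4. iBu2AlH at −78 °C gives (1S,5S,6R)-6-{[(tert-butyldimethylsilyl)oxy]methyl}-2-methylidenebicyclo[3.1.1]heptane-6-carbaldehyde F5. Wittig homologation with Ph3P=CHOMe gives tert-butyl{[(1S,5S,6S)-6-(2-methoxyethenyl)-2-methylidenebicyclo[3.1.1]heptan-6-yl]methoxy}dimethylsilane F6. Dilute HCl in THF unmasks the aldehyde and the alcohol, which close to lactol 13, and this is oxidised as in step 9 to 14.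

**Step 18 (late-stage SeO2 oxidation: yield, over-oxidation).** The fallback sets out from 26 and returns at 27. The exocyclic alkene is isomerised into the ring with RuHCl(CO)(PPh3)3 (cat., toluene, 80 °C) to (1S,5S,6S,5'R,4''R)-2,4''-dimethyldispiro[bicyclo[3.1.1]hept-2-ene-6,3'-oxolane-5',2''-oxolan]-5''-one F7. A Schenck ene reaction with singlet oxygen (O2, tetraphenylporphyrin, hν, CH2Cl2, 0 °C) attacks C3 anti to the C6 bridge and returns the double bond to the exocyclic position, as in α-pinene to trans-pinocarveol. This gives (1R,3S,5R,6S,5'R,4''R)-3-hydroperoxy-4''-methyl-2-methylidenedispiro[bicyclo[3.1.1]heptane-6,3'-oxolane-5',2''-oxolan]-5''-one F8, which is reduced in the same flask with PPh3 to 27.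

Further compounds
F1 | step 2 | (1S,5R,7R)-7-hydroxybicyclo[3.2.1]octan-2-one | O=C1CC[C@@H]2C[C@H]1[C@H](O)C2
F2 | step 2 | (1S,5R,7R)-2-oxobicyclo[3.2.1]octan-7-yl acetate | O=C1CC[C@@H]2C[C@H]1[C@H](OC(C)=O)C2
F3 | step 7 | methyl (1S,5S,6R)-6-(hydroxymethyl)-2-methylidenebicyclo[3.1.1]heptane-6-carboxylate | C=C1CC[C@H]2C[C@@H]1[C@@]2(C(=O)OC)CO
F4 | step 7 | methyl (1S,5S,6R)-6-{[(tert-butyldimethylsilyl)oxy]methyl}-2-methylidenebicyclo[3.1.1]heptane-6-carboxylate | C=C1CC[C@H]2C[C@@H]1[C@@]2(C(=O)OC)CO[Si](C)(C)C(C)(C)C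
F5 | step 7 | (1S,5S,6R)-6-{[(tert-butyldimethylsilyl)oxy]methyl}-2-methylidenebicyclo[3.1.1]heptane-6-carbaldehyde | C=C1CC[C@H]2C[C@@H]1[C@@]2(C=O)CO[Si](C)(C)C(C)(C)C
F6 | step 7 | tert-butyl{[(1S,5S,6S)-6-(2-methoxyethenyl)-2-methylidenebicyclo[3.1.1]heptan-6-yl]methoxy}dimethylsilane (E/Z mixture) | C=C1CC[C@H]2C[C@@H]1[C@@]2(C=COC)CO[Si](C)(C)C(C)(C)C
F7 | step 18 | (1S,5S,6S,5'R,4''R)-2,4''-dimethyldispiro[bicyclo[3.1.1]hept-2-ene-6,3'-oxolane-5',2''-oxolan]-5''-one | CC1=CC[C@H]2C[C@@H]1[C@@]21CO[C@@]2(C[C@@H](C)C(=O)O2)C1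
F8 | step 18 | (1R,3S,5R,6S,5'R,4''R)-3-hydroperoxy-4''-methyl-2-methylidenedispiro[bicyclo[3.1.1]heptane-6,3'-oxolane-5',2''-oxolan]-5''-one | C=C1[C@@H](OO)C[C@H]2C[C@@H]1[C@@]21CO[C@@]2(C[C@@H](C)C(=O)O2)C1
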